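**Retrosynthetic overview**
1. Target ⇒ desilylation and Steglich senecioylation of the threo epoxy alcohol ⇒ Mitsunobu inversion at C1 of the erythro epoxy alcohol.
2. Erythro epoxy alcohol ⇒ tartrate-matched Sharpless epoxidation (C10, C11) of the (1R)-dienol ⇒ ketoreductase reduction of the macrocyclic dienone.
3. Eleven-membered ring ⇒ intramolecular Nozaki–Hiyama–Kishi closure of C1–C11 (enal + (E)-2-iodoalkene).
4. Open chain ⇒ Wittig union at C6=C7 of a C1–C6 aldehyde (quaternary C4, side chain in place) with a C7–C11 iodo-phosphorane.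
5. C4 ⇒ Johnson–Claisen chirality transfer from an (R)-allylic alcohol ⇒ Noyori transfer hydrogenation of an achiral ynone; ring order: carbocycle first, oxirane second.

Assumption: the SMILES is read literally, with ring numbering C1 (acyloxy carbon), C2=C3, C4 (quaternary), C5, C6=C7(CH2OH), C8, C9, C10–C11 (epoxide, methyl on C11); this gives (1S,4R,10R,11S), 2E, 6E (CH2OH trans to C5, so C5 and C8 are cis in the ring), side chain E, and a threo relation between the C1 oxygen and the epoxide.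

Abbreviations in names: TBSO = tert-butyldimethylsilyloxy, TESO = triethylsilyloxy, PMBO = 4-methoxybenzyloxy. Macrocycle locants follow the ring numbering above.

**Step 1**
Reactants: 1 2-chloro-N-methoxy-N-methylacetamide; 2 4-methoxybenzyl alcohol
Product: 4 N-methoxy-N-methyl-2-(PMBO)acetamide, via sodium 4-methoxybenzyl oxide 3 (not isolated)
Conditions: NaH, THF, 0 °C; then 1, Bu4NI (cat.), 0 °C → rt
Reagents that add atoms: none
Why: Williamson ether synthesis, the alkoxide displacing the activated α-chloride by SN2; no stereocentre is involved.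

**Step 2**
Reactants: 5 tert-butyl(but-3-yn-1-yloxy)dimethylsilane; 4 Weinreb amide
Product: 7 6-(TBSO)-1-(PMBO)hex-3-yn-2-one, via lithium acetylide 6 (not isolated)
Conditions: n-BuLi, THF, −78 °C; then 4, −78 → −20 °C
Reagents that add atoms: none
Why: Weinreb ketone synthesis, the chelated tetrahedral adduct preventing a second addition so that the ynone appears only on work-up.

**Step 3**
Reactants: 7 ynone
Product: 8 (2R)-6-(TBSO)-1-(PMBO)hex-3-yn-2-ol
Conditions: Ru[(S,S)-TsNCHPhCHPhNH](p-cymene) (1 mol%), i-PrOH, 25 °C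
Reagents that add atoms: none
Why: Noyori asymmetric transfer hydrogenation, in which the alkyne takes the place an aryl group normally occupies next to the arene ligand, so the (S,S)-catalyst delivers hydride to the face giving the (R)-carbinol; this is the first stereocentre, set from an achiral ketone.

**Step 4**
Reactants: 8 (R)-propargylic alcohol
Product: 10 (2R,3Z)-4-iodo-6-(TBSO)-1-(PMBO)hex-3-en-2-ol, via cyclic alkenylalanate 9 (not isolated)
Conditions: NaAlH2(OCH2CH2OMe)2, THF, 0 °C → rt; then I2, −78 → 0 °C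
Reagents that add atoms: iodine, II
Why: Hydroxyl-directed trans-hydroalumination puts aluminium on the distal alkyne carbon (five-membered alkoxyalanate), and iodinolysis with retention gives the iodoalkene with iodine cis to the carbinol carbon.

**Step 5**
Reactants: 10 (Z)-iodo allylic alcohol
Product: 11 (2R,3E)-4-methyl-6-(TBSO)-1-(PMBO)hex-3-en-2-ol
Conditions: MeZnCl (3 equiv), Pd(PPh3)4 (5 mol%), THF, 25 → 45 °C
Reagents that add atoms: methylzinc chloride, C[Zn]Cl
Why: Negishi cross-coupling replaces iodine by methyl with retention, fixing the trisubstituted olefin (methyl cis to C2) that the Claisen step needs.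

**Step 6**
Reactants: 11 (R,E)-allylic alcohol; 12 triethyl orthoacetate
Product: 14 ethyl (3S,4E)-3-methyl-3-[2-(TBSO)ethyl]-6-(PMBO)hex-4-enoate, via mixed ketene acetal 13 (not isolated)
Conditions: EtCO2H (cat.), xylenes, 140 °C, EtOH distilled off
Reagents that add atoms: none
Why: Johnson–Claisen rearrangement through a chair transition state with CH2OPMB equatorial, which transfers the carbinol chirality suprafacially to the new quaternary carbon (C4 of the target) and forms the C2=C3 E-olefin.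

**Step 7**
Reactants: 14 ethyl ester
Product: 15 (3S,4E)-3-methyl-3-[2-(TBSO)ethyl]-6-(PMBO)hex-4-enal
Conditions: i-Bu2AlH (1.1 equiv), CH2Cl2, −78 °C
Reagents that add atoms: none
Why: Partial ester reduction, the tetrahedral aluminium acetal being stable at −78 °C and releasing the aldehyde only on work-up.

**Step 8**
Reactants: 15 aldehyde; 16 methyl (triphenylphosphoranylidene)acetate
Product: 17 methyl (2E,5R,6E)-5-methyl-5-[2-(TBSO)ethyl]-8-(PMBO)octa-2,6-dienoate
Conditions: CH2Cl2, rt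
Reagents that add atoms: none
Why: Wittig olefination with a stabilised ylide, which gives the E-enoate under thermodynamic control.

**Step 9**
Reactants: 17 methyl enoate
Product: 18 (3E,6R,7E)-2,6-dimethyl-6-[2-(TBSO)ethyl]-9-(PMBO)nona-3,7-dien-2-ol
Conditions: MeLi (3.5 equiv), THF, −78 → −20 °C
Reagents that add atoms: methyllithium, [Li]C
Why: Double 1,2-addition of a hard organolithium to the enoate builds the tertiary allylic alcohol of the side chain without conjugate addition.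

**Step 10**
Reactants: 18 TBS ether
Product: 19 (3R,5E)-3,7-dimethyl-3-[(1E)-3-(PMBO)prop-1-en-1-yl]oct-5-ene-1,7-diol
Conditions: Bu4NF, THF, 0 °C → rt
Reagents that add atoms: none
Why: Fluoride-mediated desilylation frees the primary alcohol while the PMB ether is untouched.

**Step 11**
Reactants: 19 diol
Product: 20 (3R,5E)-7-hydroxy-3,7-dimethyl-3-[(1E)-3-(PMBO)prop-1-en-1-yl]oct-5-enal
Conditions: Dess–Martin periodinane, CH2Cl2, 0 °C → rt
Reagents that add atoms: none
Why: Dess–Martin oxidation of the primary alcohol; the tertiary alcohol cannot be oxidised.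

**Step 12**
Reactants: 21 pent-3-yn-1-ol
Product: 23 (3E)-4-iodopent-3-en-1-ol, via alkenylzirconocene chloride 22 (not isolated)
Conditions: Cp2Zr(H)Cl (2.5 equiv), THF, rt → 45 °C; then I2, 0 °C
Reagents that add atoms: iodine, II
Why: Hydrozirconation–iodination: syn addition of Zr–H, equilibration with excess reagent to the less hindered methyl-bearing carbon, and iodinolysis with retention give the (E)-2-iodoalkene (minor regioisomer removed by chromatography).

**Step 13**
Reactants: 23 (E)-iodo alcohol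
Product: 24 (2E)-2,5-diiodopent-2-ene
Conditions: I2, PPh3, imidazole, CH2Cl2, 0 °C → rt
Reagents that add atoms: iodine, II
Why: Appel-type (Garegg–Samuelsson) iodination of the primary alcohol; the vinyl iodide is inert.

**Step 14**
Reactants: 24 diiodide; 25 ethyl (triphenylphosphoranylidene)acetate
Product: 27 ethyl (5E)-6-iodo-2-(triphenylphosphoranylidene)hept-5-enoate, via phosphonium iodide 26 (not isolated)
Conditions: MeCN, 80 °C, 48 h; then aq NaOH, CH2Cl2, 0 °C
Reagents that add atoms: none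
Why: C-alkylation of the stabilised phosphorane by SN2 at the primary iodide only (sp2 C–I does not react), then deprotonation of the salt to the α-substituted ylide.

**Step 15**
Reactants: 20 aldehyde; 27 α-substituted ylide
Product: 28 ethyl (2E,5R,7E)-9-hydroxy-2-[(3E)-4-iodopent-3-en-1-yl]-5,9-dimethyl-5-[(1E)-3-(PMBO)prop-1-en-1-yl]deca-2,7-dienoate
Conditions: toluene, 90 °C
Reagents that add atoms: none
Why: Wittig olefination with an α-alkyl stabilised ylide places the ester trans to the C5 chain, which is the C6=C7 geometry of the target (C5 and C8 cis).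

**Step 16**
Reactants: 28 enoate
Product: 29 (2E,5R,7E)-2-[(3E)-4-iodopent-3-en-1-yl]-5,9-dimethyl-5-[(1E)-3-(PMBO)prop-1-en-1-yl]deca-2,7-diene-1,9-diol
Conditions: i-Bu2AlH (3.5 equiv), CH2Cl2, −78 → −40 °C
Reagents that add atoms: none
Why: 1,2-Reduction of the enoate to the allylic alcohol by an aluminium hydride; the vinyl iodide survives at low temperature.

**Step 17**
Reactants: 29 diol
Product: 30 (3E,6R,8E,12E)-13-iodo-2,6-dimethyl-6-[(1E)-3-(PMBO)prop-1-en-1-yl]-9-[(TBSO)methyl]tetradeca-3,8,12-trien-2-ol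
Conditions: TBSCl, imidazole, CH2Cl2, 0 °C
Reagents that add atoms: tert-butyldimethylsilyl chloride, CC(C)(C)[Si](C)(C)Cl
Why: Silylation selective for the primary over the tertiary hydroxyl on steric grounds.

**Step 18**
Reactants: 30 tertiary alcohol
Product: 31 (3E,6R,8E,12E)-13-iodo-2,6-dimethyl-6-[(1E)-3-(PMBO)prop-1-en-1-yl]-9-[(TBSO)methyl]-2-(TESO)tetradeca-3,8,12-triene
Conditions: TESOTf, 2,6-lutidine, CH2Cl2, −78 → 0 °C
Reagents that add atoms: triethylsilyl trifluoromethanesulfonate, CC[Si](CC)(CC)OS(=O)(=O)C(F)(F)F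
Why: Silyl triflate silylation of the hindered tertiary alcohol, masking it for the later epoxidation and Mitsunobu steps.

**Step 19**
Reactants: 31 PMB ether
Product: 32 (2E,4R,6E,10E)-11-iodo-4-methyl-4-[(2E)-4-methyl-4-(TESO)pent-2-en-1-yl]-7-[(TBSO)methyl]dodeca-2,6,10-trien-1-ol
Conditions: DDQ, CH2Cl2/pH 7 buffer (KH2PO4/K2HPO4), 0 °C
Reagents that add atoms: none
Why: Oxidative cleavage of the electron-rich PMB ether by DDQ; silyl ethers and the vinyl iodide are inert under buffered conditions.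

**Step 20**
Reactants: 32 allylic alcohol
Product: 33 (2E,4R,6E,10E)-11-iodo-4-methyl-4-[(2E)-4-methyl-4-(TESO)pent-2-en-1-yl]-7-[(TBSO)methyl]dodeca-2,6,10-trienal
Conditions: MnO2 (20 equiv), CH2Cl2, rt
Reagents that add atoms: none
Why: MnO2 oxidation, selective for the allylic alcohol with retention of the E-olefin; the enal has no γ-hydrogen and cannot deconjugate.

**Step 21**
Reactants: 33 iodo-enal
Product: 35 (2E,4R,6E,10E)-4,11-dimethyl-4-[(2E)-4-methyl-4-(TESO)pent-2-en-1-yl]-7-[(TBSO)methyl]cycloundeca-2,6,10-trien-1-ol (both C1 epimers), via alkenylchromium dichloride 34 (not isolated)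
Conditions: CrCl2 (12 equiv), NiCl2 (0.1 equiv), DMSO, 25 °C, 2 mM, slow addition of 33
Reagents that add atoms: none
Why: Intramolecular Nozaki–Hiyama–Kishi reaction: zerovalent nickel inserts into the C–I bond, transmetallation gives the alkenylchromium with retained geometry, and its chemoselective addition to the aldehyde at high dilution closes the eleven-membered ring; C1 forms as an epimer mixture that the next step erases.

**Step 22**
Reactants: 35 dienol epimers
Product: 36 (2E,4R,6E,10E)-4,11-dimethyl-4-[(2E)-4-methyl-4-(TESO)pent-2-en-1-yl]-7-[(TBSO)methyl]cycloundeca-2,6,10-trien-1-one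
Conditions: Dess–Martin periodinane, CH2Cl2, 0 °C → rt
Reagents that add atoms: none
Why: Dess–Martin oxidation converges both C1 epimers on one cross-conjugated dienone.

**Step 23**
Reactants: 36 dienone
Product: 37 (1R,2E,4R,6E,10E)-4,11-dimethyl-4-[(2E)-4-methyl-4-(TESO)pent-2-en-1-yl]-7-[(TBSO)methyl]cycloundeca-2,6,10-trien-1-ol
Conditions: ketoreductase (NADPH-dependent alcohol dehydrogenase; (R)-selective member of a screening panel), NADP+ (cat.), i-PrOH/KH2PO4–K2HPO4 buffer pH 7 (1:4), DMSO (10%), 30 °C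
Reagents that add atoms: none
Why: Enzymatic asymmetric ketone reduction: the ketoreductase binds the dienone in one orientation and passes hydride from NADPH (recycled by i-PrOH) to a single face of C1=O, giving the (1R)-alcohol without touching the olefins.

**Step 24**
Reactants: 37 (1R)-dienol
Product: 38 (1R,2E,4R,6E,10R,11R)-10,11-epoxy-4,11-dimethyl-4-[(2E)-4-methyl-4-(TESO)pent-2-en-1-yl]-7-[(TBSO)methyl]cycloundeca-2,6-dien-1-ol
Conditions: Ti(OiPr)4 (0.2 equiv), D-(−)-diisopropyl tartrate (0.24 equiv), t-BuOOH (1.5 equiv), 4 Å MS, CH2Cl2, −20 °C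
Reagents that add atoms: tert-butyl hydroperoxide, CC(C)(C)OO
Why: Sharpless asymmetric epoxidation in the matched sense: with D-(−)-tartrate the (1R)-carbinol is the fast-reacting configuration and oxygen goes to the C10=C11 face that gives the erythro epoxy alcohol with the epoxide of the target, while C2=C3 is both mismatched and less electron-rich.

**Step 25**
Reactants: 38 erythro epoxy alcohol
Product: 39 (1S,2E,4R,6E,10R,11S)-10,11-epoxy-4,11-dimethyl-4-[(2E)-4-methyl-4-(TESO)pent-2-en-1-yl]-7-[(TBSO)methyl]cycloundeca-2,6-dien-1-yl 4-nitrobenzoate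
Conditions: 4-nitrobenzoic acid, PPh3, DIAD, toluene, 0 °C → rt
Reagents that add atoms: 4-nitrobenzoic acid, O=C(O)c1ccc(cc1)[N+](=O)[O-]
Why: Mitsunobu reaction: SN2 displacement of the alkoxyphosphonium by the carboxylate inverts C1 from R to S and so turns the erythro into the threo array of the target; the SN2′ terminus C3 is shielded by the quaternary C4.

**Step 26**
Reactants: 39 nitrobenzoate
Product: 40 (1S,2E,4R,6E,10R,11R)-10,11-epoxy-4,11-dimethyl-4-[(2E)-4-methyl-4-(TESO)pent-2-en-1-yl]-7-[(TBSO)methyl]cycloundeca-2,6-dien-1-ol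
Conditions: K2CO3 (0.2 equiv), MeOH, 0 °C
Reagents that add atoms: none
Why: Base-catalysed transesterification removes the activated aryl ester; a Payne rearrangement is not possible because the neighbouring epoxide carbon is fully substituted.

**Step 27**
Reactants: 40 threo epoxy alcohol; 41 3-methylbut-2-enoic acid
Product: 43 (1S,2E,4R,6E,10R,11S)-10,11-epoxy-4,11-dimethyl-4-[(2E)-4-methyl-4-(TESO)pent-2-en-1-yl]-7-[(TBSO)methyl]cycloundeca-2,6-dien-1-yl 3-methylbut-2-enoate, via O-acylisourea 42 (not isolated)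
Conditions: 41 (3 equiv), DCC, DMAP, CH2Cl2, 0 °C → rt
Reagents that add atoms: none
Why: Steglich esterification with retention at C1; DMAP acyl transfer without a strong base avoids deconjugation of the senecioyl group.

**Step 28**
Reactants: 43 bis-silyl ether
Product: 44 CNP0248133.1
Conditions: Bu4NF, AcOH (1:1), THF, 0 °C → rt
Reagents that add atoms: none
Why: Buffered fluoride desilylation removes the primary TBS and tertiary TES ethers while the epoxide and the conjugated ester survive.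

**Compound list**
1 | 2-chloro-N-methoxy-N-methylacetamide | CON(C)C(=O)CCl | starting material
2 | 4-methoxybenzyl alcohol | COc1ccc(CO)cc1 | starting material
3 | sodium 4-methoxybenzyl oxide | COc1ccc(C[O-])cc1.[Na+] | intermediate
4 | N-methoxy-N-methyl-2-(PMBO)acetamide | CON(C)C(=O)COCc1ccc(OC)cc1 | intermediate
5 | tert-butyl(but-3-yn-1-yloxy)dimethylsilane | C#CCCO[Si](C)(C)C(C)(C)C | starting material
6 | lithium acetylide of 5 | [Li]C#CCCO[Si](C)(C)C(C)(C)C | intermediate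
7 | 6-(TBSO)-1-(PMBO)hex-3-yn-2-one | COc1ccc(COCC(=O)C#CCCO[Si](C)(C)C(C)(C)C)cc1 | intermediate
8 | (2R)-6-(TBSO)-1-(PMBO)hex-3-yn-2-ol | COc1ccc(COC[C@H](O)C#CCCO[Si](C)(C)C(C)(C)C)cc1 | intermediate
9 | sodium cyclic alkenylalanate of 8 (five-membered C=C–Al–O chelate, Al on C4) | [Na+].COCCO[Al-]1(OCCOC)O[C@@H](COCc2ccc(OC)cc2)C=C1CCO[Si](C)(C)C(C)(C)C | intermediate
10 | (2R,3Z)-4-iodo-6-(TBSO)-1-(PMBO)hex-3-en-2-ol | COc1ccc(COC[C@H](O)/C=C(\I)CCO[Si](C)(C)C(C)(C)C)cc1 | intermediate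
11 | (2R,3E)-4-methyl-6-(TBSO)-1-(PMBO)hex-3-en-2-ol | COc1ccc(COC[C@H](O)/C=C(\C)CCO[Si](C)(C)C(C)(C)C)cc1 | intermediate
12 | triethyl orthoacetate | CCOC(C)(OCC)OCC | starting material
13 | mixed ketene acetal of 11 (1-ethoxyvinyl ether on the C2 oxygen) | COc1ccc(COC[C@H](OC(=C)OCC)/C=C(\C)CCO[Si](C)(C)C(C)(C)C)cc1 | intermediate
14 | ethyl (3S,4E)-3-methyl-3-[2-(TBSO)ethyl]-6-(PMBO)hex-4-enoate | COc1ccc(COC/C=C/[C@](C)(CC(=O)OCC)CCO[Si](C)(C)C(C)(C)C)cc1 | intermediate
15 | (3S,4E)-3-methyl-3-[2-(TBSO)ethyl]-6-(PMBO)hex-4-enal | COc1ccc(COC/C=C/[C@](C)(CC=O)CCO[Si](C)(C)C(C)(C)C)cc1 | intermediate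
16 | methyl (triphenylphosphoranylidene)acetate | COC(=O)C=P(c1ccccc1)(c1ccccc1)c1ccccc1 | starting material
17 | methyl (2E,5R,6E)-5-methyl-5-[2-(TBSO)ethyl]-8-(PMBO)octa-2,6-dienoate | COc1ccc(COC/C=C/[C@](C)(C/C=C/C(=O)OC)CCO[Si](C)(C)C(C)(C)C)cc1 | intermediate
18 | (3E,6R,7E)-2,6-dimethyl-6-[2-(TBSO)ethyl]-9-(PMBO)nona-3,7-dien-2-ol | COc1ccc(COC/C=C/[C@](C)(C/C=C/C(C)(C)O)CCO[Si](C)(C)C(C)(C)C)cc1 | intermediate
19 | (3R,5E)-3,7-dimethyl-3-[(1E)-3-(PMBO)prop-1-en-1-yl]oct-5-ene-1,7-diol | COc1ccc(COC/C=C/[C@](C)(C/C=C/C(C)(C)O)CCO)cc1 | intermediate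
20 | (3R,5E)-7-hydroxy-3,7-dimethyl-3-[(1E)-3-(PMBO)prop-1-en-1-yl]oct-5-enal | COc1ccc(COC/C=C/[C@](C)(C/C=C/C(C)(C)O)CC=O)cc1 | intermediate
21 | pent-3-yn-1-ol | CC#CCCO | starting material
22 | alkenylzirconocene chloride from 21 (Zr on C4 syn to H on C3; hydroxyl as its Cp2Zr(Cl) alkoxide) | Cl[Zr](OCC/C=C(\C)[Zr](Cl)(C1C=CC=C1)C1C=CC=C1)(C1C=CC=C1)C1C=CC=C1 | intermediate
23 | (3E)-4-iodopent-3-en-1-ol | OCC/C=C(\C)I | intermediate
24 | (2E)-2,5-diiodopent-2-ene | ICC/C=C(\C)I | intermediate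
25 | ethyl (triphenylphosphoranylidene)acetate | CCOC(=O)C=P(c1ccccc1)(c1ccccc1)c1ccccc1 | starting material
26 | [(5E)-1-ethoxy-6-iodo-1-oxohept-5-en-2-yl]triphenylphosphonium iodide | CCOC(=O)C(CC/C=C(\C)I)[P+](c1ccccc1)(c1ccccc1)c1ccccc1.[I-] | intermediate
27 | ethyl (5E)-6-iodo-2-(triphenylphosphoranylidene)hept-5-enoate | CCOC(=O)C(CC/C=C(\C)I)=P(c1ccccc1)(c1ccccc1)c1ccccc1 | intermediate
28 | ethyl (2E,5R,7E)-9-hydroxy-2-[(3E)-4-iodopent-3-en-1-yl]-5,9-dimethyl-5-[(1E)-3-(PMBO)prop-1-en-1-yl]deca-2,7-dienoate | COc1ccc(COC/C=C/[C@](C)(C/C=C/C(C)(C)O)C/C=C(\CC/C=C(\C)I)C(=O)OCC)cc1 | intermediate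
29 | (2E,5R,7E)-2-[(3E)-4-iodopent-3-en-1-yl]-5,9-dimethyl-5-[(1E)-3-(PMBO)prop-1-en-1-yl]deca-2,7-diene-1,9-diol | COc1ccc(COC/C=C/[C@](C)(C/C=C/C(C)(C)O)C/C=C(\CC/C=C(\C)I)CO)cc1 | intermediate
30 | (3E,6R,8E,12E)-13-iodo-2,6-dimethyl-6-[(1E)-3-(PMBO)prop-1-en-1-yl]-9-[(TBSO)methyl]tetradeca-3,8,12-trien-2-ol | COc1ccc(COC/C=C/[C@](C)(C/C=C/C(C)(C)O)C/C=C(\CC/C=C(\C)I)CO[Si](C)(C)C(C)(C)C)cc1 | intermediate
31 | (3E,6R,8E,12E)-13-iodo-2,6-dimethyl-6-[(1E)-3-(PMBO)prop-1-en-1-yl]-9-[(TBSO)methyl]-2-(TESO)tetradeca-3,8,12-triene | COc1ccc(COC/C=C/[C@](C)(C/C=C/C(C)(C)O[Si](CC)(CC)CC)C/C=C(\CC/C=C(\C)I)CO[Si](C)(C)C(C)(C)C)cc1 | intermediate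
32 | (2E,4R,6E,10E)-11-iodo-4-methyl-4-[(2E)-4-methyl-4-(TESO)pent-2-en-1-yl]-7-[(TBSO)methyl]dodeca-2,6,10-trien-1-ol | OC/C=C/[C@](C)(C/C=C/C(C)(C)O[Si](CC)(CC)CC)C/C=C(\CC/C=C(\C)I)CO[Si](C)(C)C(C)(C)C | intermediate
33 | (2E,4R,6E,10E)-11-iodo-4-methyl-4-[(2E)-4-methyl-4-(TESO)pent-2-en-1-yl]-7-[(TBSO)methyl]dodeca-2,6,10-trienal | O=C/C=C/[C@](C)(C/C=C/C(C)(C)O[Si](CC)(CC)CC)C/C=C(\CC/C=C(\C)I)CO[Si](C)(C)C(C)(C)C | intermediate
34 | alkenylchromium dichloride from 33 (CrCl2 in place of iodine, geometry retained) | O=C/C=C/[C@](C)(C/C=C/C(C)(C)O[Si](CC)(CC)CC)C/C=C(\CC/C=C(\C)[Cr](Cl)Cl)CO[Si](C)(C)C(C)(C)C | intermediate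
35 | (2E,4R,6E,10E)-4,11-dimethyl-4-[(2E)-4-methyl-4-(TESO)pent-2-en-1-yl]-7-[(TBSO)methyl]cycloundeca-2,6,10-trien-1-ol, both C1 epimers | OC1/C=C/[C@](C)(C/C=C/C(C)(C)O[Si](CC)(CC)CC)C/C=C(/CO[Si](C)(C)C(C)(C)C)CC/C=C1\C | intermediate
36 | (2E,4R,6E,10E)-4,11-dimethyl-4-[(2E)-4-methyl-4-(TESO)pent-2-en-1-yl]-7-[(TBSO)methyl]cycloundeca-2,6,10-trien-1-one | O=C1/C=C/[C@](C)(C/C=C/C(C)(C)O[Si](CC)(CC)CC)C/C=C(/CO[Si](C)(C)C(C)(C)C)CC/C=C1\C | intermediate
37 | (1R,2E,4R,6E,10E)-4,11-dimethyl-4-[(2E)-4-methyl-4-(TESO)pent-2-en-1-yl]-7-[(TBSO)methyl]cycloundeca-2,6,10-trien-1-ol | O[C@@H]1/C=C/[C@](C)(C/C=C/C(C)(C)O[Si](CC)(CC)CC)C/C=C(/CO[Si](C)(C)C(C)(C)C)CC/C=C1\C | intermediate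
38 | (1R,2E,4R,6E,10R,11R)-10,11-epoxy-4,11-dimethyl-4-[(2E)-4-methyl-4-(TESO)pent-2-en-1-yl]-7-[(TBSO)methyl]cycloundeca-2,6-dien-1-ol (erythro; C11 is spatially as in the target, the descriptor reads R only because the free hydroxyl lowers the rank of C1) | O[C@@H]1/C=C/[C@](C)(C/C=C/C(C)(C)O[Si](CC)(CC)CC)C/C=C(/CO[Si](C)(C)C(C)(C)C)CC[C@H]2O[C@]12C | intermediate
39 | (1S,2E,4R,6E,10R,11S)-10,11-epoxy-4,11-dimethyl-4-[(2E)-4-methyl-4-(TESO)pent-2-en-1-yl]-7-[(TBSO)methyl]cycloundeca-2,6-dien-1-yl 4-nitrobenzoate | O=C(O[C@H]1/C=C/[C@](C)(C/C=C/C(C)(C)O[Si](CC)(CC)CC)C/C=C(/CO[Si](C)(C)C(C)(C)C)CC[C@H]2O[C@]12C)c1ccc([N+](=O)[O-])cc1 | intermediate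
40 | (1S,2E,4R,6E,10R,11R)-10,11-epoxy-4,11-dimethyl-4-[(2E)-4-methyl-4-(TESO)pent-2-en-1-yl]-7-[(TBSO)methyl]cycloundeca-2,6-dien-1-ol (threo; C11 spatially as in the target) | O[C@H]1/C=C/[C@](C)(C/C=C/C(C)(C)O[Si](CC)(CC)CC)C/C=C(/CO[Si](C)(C)C(C)(C)C)CC[C@H]2O[C@]12C | intermediate
41 | 3-methylbut-2-enoic acid | CC(C)=CC(=O)O | starting material
42 | O-(3-methylbut-2-enoyl)-N,N'-dicyclohexylisourea | CC(C)=CC(=O)OC(=NC1CCCCC1)NC1CCCCC1 | intermediate
43 | (1S,2E,4R,6E,10R,11S)-10,11-epoxy-4,11-dimethyl-4-[(2E)-4-methyl-4-(TESO)pent-2-en-1-yl]-7-[(TBSO)methyl]cycloundeca-2,6-dien-1-yl 3-methylbut-2-enoate | CC(C)=CC(=O)O[C@H]1/C=C/[C@](C)(C/C=C/C(C)(C)O[Si](CC)(CC)CC)C/C=C(/CO[Si](C)(C)C(C)(C)C)CC[C@H]2O[C@]12C | intermediate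
44 | CNP0248133.1, (1S,2E,4R,6E,10R,11S)-10,11-epoxy-4-[(2E)-4-hydroxy-4-methylpent-2-en-1-yl]-7-(hydroxymethyl)-4,11-dimethylcycloundeca-2,6-dien-1-yl 3-methylbut-2-enoate | CC(C)=CC(=O)O[C@H]1/C=C/[C@](C)(C/C=C/C(C)(C)O)C/C=C(/CO)CC[C@H]2O[C@]12C | target

**Totals**
Total step count: 28. Longest linear sequence: 25 steps (steps 1–11, then 15–28); steps 12–14 are a three-step side branch to phosphorane 27.

**Three steps most likely to fail**

Step 21, the eleven-membered Nozaki–Hiyama–Kishi closure, may be defeated by ring strain and oligomerisation. The fallback closes the same C1–C11 bond at the ketone oxidation level by an intramolecular acyl Stille coupling, with no carbonyl addition and no chromium. It sets out from 33: Pd(PPh3)4 and (Me3Sn)2 in toluene at 80 °C exchange iodine for tin to give the alkenylstannane enal F1. Buffered chlorite oxidation (NaClO2, NaH2PO4, 2-methylbut-2-ene) gives the stannyl trienoic acid F2. 1-Chloro-N,N,2-trimethylprop-1-en-1-amine converts this under neutral conditions into the acid chloride F3, which is added slowly to Pd2(dba)3/P(2-furyl)3 in THF at 60 °C and 1 mM. The product is dienone 36, where the route is rejoined; steps 21 and 22 are bypassed.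

Step 23, the ketoreductase reduction, may fail because the lipophilic macrocyclic dienone is not accepted or is reduced with low selectivity. The fallback drops the redox correction and lets the epoxidation catalyst sort the epimers. It sets out from the epimer mixture 35: under the conditions of step 24, with t-BuOOH limited to the (1R) content, only the (1R)-epimer is matched and is epoxidised to 38, where the route is rejoined. The unreacted (1S)-dienol F4 is separated, oxidised to 36 with Dess–Martin periodinane and reduced with NaBH4/CeCl3 back to 35 for another pass.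

Step 25, the Mitsunobu inversion, is an SN2 displacement at a carbinol flanked by a fully substituted epoxide carbon and may be slow or give retention. The fallback inverts C1 by oxidation and catalyst-controlled reduction instead of substitution. It sets out from 38: Dess–Martin periodinane gives the epoxy enone F5. Chelating hydrides such as Zn(BH4)2 or NaBH4/CeCl3 would return the erythro alcohol 38, so the ketone is reduced with an (S)-selective ketoreductase (NADP+, i-PrOH, buffer pH 7). This gives the threo alcohol 40, where the route is rejoined; steps 25 and 26 are bypassed.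

**Further compounds**
F1 | step 21 | (2E,4R,6E,10E)-4-methyl-4-[(2E)-4-methyl-4-(TESO)pent-2-en-1-yl]-7-[(TBSO)methyl]-11-(trimethylstannyl)dodeca-2,6,10-trienal | O=C/C=C/[C@](C)(C/C=C/C(C)(C)O[Si](CC)(CC)CC)C/C=C(\CC/C=C(\C)[Sn](C)(C)C)CO[Si](C)(C)C(C)(C)C
F2 | step 21 | (2E,4R,6E,10E)-4-methyl-4-[(2E)-4-methyl-4-(TESO)pent-2-en-1-yl]-7-[(TBSO)methyl]-11-(trimethylstannyl)dodeca-2,6,10-trienoic acid | OC(=O)/C=C/[C@](C)(C/C=C/C(C)(C)O[Si](CC)(CC)CC)C/C=C(\CC/C=C(\C)[Sn](C)(C)C)CO[Si](C)(C)C(C)(C)C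
F3 | step 21 | (2E,4R,6E,10E)-4-methyl-4-[(2E)-4-methyl-4-(TESO)pent-2-en-1-yl]-7-[(TBSO)methyl]-11-(trimethylstannyl)dodeca-2,6,10-trienoyl chloride | ClC(=O)/C=C/[C@](C)(C/C=C/C(C)(C)O[Si](CC)(CC)CC)C/C=C(\CC/C=C(\C)[Sn](C)(C)C)CO[Si](C)(C)C(C)(C)C
F4 | step 23 | (1S,2E,4R,6E,10E)-4,11-dimethyl-4-[(2E)-4-methyl-4-(TESO)pent-2-en-1-yl]-7-[(TBSO)methyl]cycloundeca-2,6,10-trien-1-ol | O[C@H]1/C=C/[C@](C)(C/C=C/C(C)(C)O[Si](CC)(CC)CC)C/C=C(/CO[Si](C)(C)C(C)(C)C)CC/C=C1\C
F5 | step 25 | (2E,4R,6E,10R,11S)-10,11-epoxy-4,11-dimethyl-4-[(2E)-4-methyl-4-(TESO)pent-2-en-1-yl]-7-[(TBSO)methyl]cycloundeca-2,6-dien-1-one | O=C1/C=C/[C@](C)(C/C=C/C(C)(C)O[Si](CC)(CC)CC)C/C=C(/CO[Si](C)(C)C(C)(C)C)CC[C@H]2O[C@]12C
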